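**Retrosynthetic overview**

1. Germacrane numbering is used: ring C1–C10, oxirane on C4–C5, OAc on C6, C7 carries the C11–C13 branch, OBz on C8, E-alkene C1=C10. Late stage: isopropyl from isopropenyl (hydrogenation), the C8 benzoate from a C8–B bond (oxidation with retention, then benzoylation), the C6 acetate by acetylation.
2. Key disconnection C6–C7: the ten-membered carbocycle from an acyclic cis-epoxy aldehyde bearing a terminal 2-methyl-1,3-diene plus B2pin2, by platinum-catalysed 1,4-diboration and ring-closing allylboration in one flask. This closes the ring and sets C6, C7 and C8.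
3. Enabling feature: on the ten-membered ring, C7 with its three-carbon branch lies between the two oxygen-bearing carbons C6 and C8, O6 is cis to the branch, and C6 is next to the C4–C5 oxirane. This is the retron of a (Z)-allylboronate adding to an α,β-epoxy aldehyde with a second boron left on C8.
4. The acyclic C15 chain from nerol (C6–C5–C4(C15)–C3–C2–C1=C10(C14)–C9) and 2-methylbut-1-en-3-yne (C8, C7, C11–C13) by allylic oxidation, bromination and alkenyl–allyl cross-coupling; the oxirane by Sharpless epoxidation of the Z-allylic alcohol.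
5. Ring order: oxirane first (step 6), ten-membered carbocycle second (step 8).

Key step: step 8

Remark: C7 changes from S (compounds 14–16) to R (17–19), and C2 of the oxirane from R (10) to S (11), only because the CIP priorities change; no centre is inverted.
The TADDOL-derived phenylphosphonite (3,5-dimethylphenyl groups) is defined as the antipode that gives the 8S boronate.

**Route**

Step 1
Reactants: 1 nerol
Product: 2 tert-butyl{[(2Z)-3,7-dimethylocta-2,6-dien-1-yl]oxy}diphenylsilane
Conditions: TBDPSCl, imidazole, CH2Cl2, 0 °C to rt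
Reagents that add atoms: tert-butyl(chloro)diphenylsilane, CC(C)(C)[Si](Cl)(c1ccccc1)c1ccccc1
Why: Imidazole-promoted silylation of the primary allylic alcohol gives a bulky silyl ether that should survive the oxidation, bromination and organometallic coupling that follow.

Step 2
Reactants: 2 tert-butyl{[(2Z)-3,7-dimethylocta-2,6-dien-1-yl]oxy}diphenylsilane
Product: 3 (2E,6Z)-8-[(tert-butyldiphenylsilyl)oxy]-2,6-dimethylocta-2,6-dien-1-ol
Conditions: SeO2 (cat.), t-BuOOH, salicylic acid (cat.), CH2Cl2, 0 °C to rt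
Reagents that add atoms: tert-butyl hydroperoxide, CC(C)(C)OO
Why: SeO2-catalysed allylic hydroxylation (ene reaction, then [2,3]-sigmatropic shift) is selective for the E-methyl group of the terminal prenyl unit and should give the E-allylic alcohol, the alkene next to the silyloxy group being deactivated.

Step 3
Reactants: 3 (2E,6Z)-8-[(tert-butyldiphenylsilyl)oxy]-2,6-dimethylocta-2,6-dien-1-ol
Product: 4 {[(2Z,6E)-8-bromo-3,7-dimethylocta-2,6-dien-1-yl]oxy}(tert-butyl)diphenylsilane
Conditions: CBr4, PPh3, CH2Cl2, 0 °C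
Reagents that add atoms: carbon tetrabromide, BrC(Br)(Br)Br
Why: The Appel reaction converts the primary allylic alcohol into the bromide under neutral conditions without allylic transposition or loss of alkene geometry.

Step 4
Reactants: 4 {[(2Z,6E)-8-bromo-3,7-dimethylocta-2,6-dien-1-yl]oxy}(tert-butyl)diphenylsilane; 5 2-methylbut-1-en-3-yne; 6 Cp2Zr(H)Cl
Product: 8 tert-butyldiphenyl{[(2Z,6E,9E)-3,7,11-trimethyldodeca-2,6,9,11-tetraen-1-yl]oxy}silane, via dienylzirconocene chloride 7 (not isolated)
Conditions: 5, Cp2Zr(H)Cl, THF, rt; then 4, Pd(PPh3)4 (5 mol %), THF, 0 °C to rt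
Reagents that add atoms: none
Why: Syn hydrozirconation of the terminal alkyne places zirconium on the terminal carbon, and the E-dienylzirconium should then couple at the unsubstituted end of the π-allylpalladium formed from 4 (Negishi-type alkenyl–allyl cross-coupling) with retention of all alkene geometries.

Step 5
Reactants: 8 tert-butyldiphenyl{[(2Z,6E,9E)-3,7,11-trimethyldodeca-2,6,9,11-tetraen-1-yl]oxy}silane
Product: 9 (2Z,6E,9E)-3,7,11-trimethyldodeca-2,6,9,11-tetraen-1-ol
Conditions: Bu4NF, THF, 0 °C to rt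
Reagents that add atoms: none
Why: Fluoride cleaves the Si–O bond and should leave the polyene untouched.

Step 6
Reactants: 9 (2Z,6E,9E)-3,7,11-trimethyldodeca-2,6,9,11-tetraen-1-ol
Product: 10 [(2R,3S)-3-[(3E,6E)-4,8-dimethylnona-3,6,8-trien-1-yl]-3-methyloxiran-2-yl]methanol
Conditions: Ti(OiPr)4 (cat.), D-(−)-diethyl tartrate, t-BuOOH, 4 Å molecular sieves, CH2Cl2, −20 °C
Reagents that add atoms: tert-butyl hydroperoxide, CC(C)(C)OO
Why: In the Sharpless asymmetric epoxidation the titanium tartrate delivers oxygen only to the alkene of the allylic alcohol, and with D-(−)-tartrate the nerol-type Z-alkene should give the (2R,3S) cis-epoxide, which sets C4 and C5 of the target.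

Step 7
Reactants: 10 [(2R,3S)-3-[(3E,6E)-4,8-dimethylnona-3,6,8-trien-1-yl]-3-methyloxiran-2-yl]methanol
Product: 11 (2S,3S)-3-[(3E,6E)-4,8-dimethylnona-3,6,8-trien-1-yl]-3-methyloxirane-2-carbaldehyde
Conditions: PhI(OAc)2, TEMPO (cat.), CH2Cl2, rt
Reagents that add atoms: none
Why: TEMPO-catalysed oxidation stops at the aldehyde and is mild enough for the cis-epoxide and the diene, and the oxirane carbon next to the carbonyl should not epimerise because its enolisation is strongly disfavoured.

Step 8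
Reactants: 11 (2S,3S)-3-[(3E,6E)-4,8-dimethylnona-3,6,8-trien-1-yl]-3-methyloxirane-2-carbaldehyde; 12 bis(pinacolato)diboron
Product: 15 (1(10)E,4S,5R,6R,7S,8S)-4,5-epoxy-8-(4,4,5,5-tetramethyl-1,3,2-dioxaborolan-2-yl)germacra-1(10),11-dien-6-ol, via acyclic bis(boronate) aldehyde 13 (not isolated), via cyclic O-boryl boronate 14 (not isolated)
Conditions: Pt(dba)3 (10 mol %), TADDOL-derived phenylphosphonite (12 mol %, enantiomer chosen for the 8S configuration of 15), 12, degassed toluene, 60 °C, slow addition of 11 (final 0.005 M), then 80 °C; aq NH4Cl work-up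
Reagents that add atoms: none
Why: Proposed new method: zerovalent platinum should add the B–B bond of 12 across the s-cis diene of 11 (oxidative addition, diene insertion to a boryl allylplatinum, reductive elimination) to give the (Z)-1,4-bis(boronate) 13, whose primary allylboronate then adds through its γ-carbon C7 to the tethered aldehyde carbon C6 in a closed six-membered chair (B–O–C6–C7–C11–C12), passing boron to oxygen (14) and shifting the alkene into the isopropenyl group. The closest known reaction type is the intermolecular one-flask sequence of platinum-catalysed enantioselective 1,4-diboration of an (E)-1,3-diene and allylboration of an added aldehyde, together with ring closures of smaller rings by intramolecular allylboration; running both as a cascade that closes a ten-membered ring is new. The ten-membered carbocycle closes by C6–C7 bond formation as a 10-exo-trig addition to the carbonyl group (SE2′ at the allyl unit), the oxirane being carried through intact. C8 is set in the diboration by the chiral phosphonite on platinum (enantiofacial boryl transfer to the diene terminus) and its C–B bond is a masked hydroxyl; C7 follows from C8 because allylic 1,3-strain with C12 holds H8 in the plane of the Z-allyl unit, so that the tether (C9 onward) lies on the attacked face and the aldehyde enters anti to the C8–B bond; C6 follows from the chair with C8 axial (Z geometry) and the oxirane carbon C5 equatorial, which places O6 cis to the C7 branch, and this is also the Felkin–Anh face of the aldehyde, anti to the C5–O bond, so the controlling elements reinforce each other. The step needs site selectivity (only the conjugated diene can bind platinum as an s-cis diene, the trisubstituted alkene being inert), regioselectivity in the allylation (the CH2–B terminus attacks through monosubstituted C7, whereas the C8–B unit would have to form a quaternary centre at C11) and ring closure over oligomerisation, which the cis-oxirane and the E-alkene favour as turn elements and slow addition at high dilution enforces.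

Step 9
Reactants: 15 (1(10)E,4S,5R,6R,7S,8S)-4,5-epoxy-8-(4,4,5,5-tetramethyl-1,3,2-dioxaborolan-2-yl)germacra-1(10),11-dien-6-ol
Product: 16 (1(10)E,4S,5R,6R,7S,8S)-4,5-epoxy-8-(4,4,5,5-tetramethyl-1,3,2-dioxaborolan-2-yl)germacra-1(10),11-dien-6-yl acetate
Conditions: Ac2O, pyridine, DMAP (cat.), CH2Cl2, 0 °C to rt
Reagents that add atoms: acetic anhydride, CC(=O)OC(C)=O
Why: DMAP-catalysed acetylation of the only free hydroxyl should proceed cleanly, the secondary alkyl pinacol boronate being inert to these conditions.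

Step 10
Reactants: 16 (1(10)E,4S,5R,6R,7S,8S)-4,5-epoxy-8-(4,4,5,5-tetramethyl-1,3,2-dioxaborolan-2-yl)germacra-1(10),11-dien-6-yl acetate
Product: 17 (1(10)E,4S,5R,6R,7R,8S)-6-acetoxy-4,5-epoxygermacra-1(10),11-dien-8-ol
Conditions: NaBO3·4H2O, THF/H2O, 0 °C to rt
Reagents that add atoms: sodium perborate, [Na+].[O-]OB=O
Why: Perborate oxidation of the C–B bond (1,2-shift of carbon from boron to oxygen) proceeds with retention and should give the 8S carbinol under conditions mild enough for the acetate, the epoxide and both alkenes.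

Step 11
Reactants: 17 (1(10)E,4S,5R,6R,7R,8S)-6-acetoxy-4,5-epoxygermacra-1(10),11-dien-8-ol
Product: 18 (1(10)E,4S,5R,6R,7R,8S)-6-acetoxy-4,5-epoxygermacra-1(10),11-dien-8-yl benzoate
Conditions: BzCl, pyridine, DMAP (cat.), CH2Cl2, 0 °C to rt
Reagents that add atoms: benzoyl chloride, O=C(Cl)c1ccccc1
Why: DMAP-catalysed benzoylation should acylate the C8 alcohol, the only free hydroxyl, without disturbing the C6 acetate.

Step 12
Reactants: 18 (1(10)E,4S,5R,6R,7R,8S)-6-acetoxy-4,5-epoxygermacra-1(10),11-dien-8-yl benzoate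
Product: 19 (1(10)E,4S,5R,6R,7R,8S)-6-acetoxy-4,5-epoxygermacr-1(10)-en-8-yl benzoate
Conditions: H2 (1 atm), RhCl(PPh3)3 (cat.), benzene, rt
Reagents that add atoms: none
Why: Homogeneous hydrogenation with RhCl(PPh3)3 should reduce the 1,1-disubstituted isopropenyl alkene much faster than the trisubstituted ring alkene and leave the epoxide and esters untouched, creating no new stereocentre.

**Compound list**

1 | nerol, (2Z)-3,7-dimethylocta-2,6-dien-1-ol | OC/C=C(C)\CCC=C(C)C | starting material
2 | tert-butyl{[(2Z)-3,7-dimethylocta-2,6-dien-1-yl]oxy}diphenylsilane | CC(C)=CCC/C(C)=C\CO[Si](c1ccccc1)(c1ccccc1)C(C)(C)C | intermediate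
3 | (2E,6Z)-8-[(tert-butyldiphenylsilyl)oxy]-2,6-dimethylocta-2,6-dien-1-ol | OC/C(C)=C/CC/C(C)=C\CO[Si](c1ccccc1)(c1ccccc1)C(C)(C)C | intermediate
4 | {[(2Z,6E)-8-bromo-3,7-dimethylocta-2,6-dien-1-yl]oxy}(tert-butyl)diphenylsilane | BrC/C(C)=C/CC/C(C)=C\CO[Si](c1ccccc1)(c1ccccc1)C(C)(C)C | intermediate
5 | 2-methylbut-1-en-3-yne | C=C(C)C#C | starting material
6 | chloridobis(cyclopentadienyl)hydridozirconium, Cp2Zr(H)Cl | [H][Zr](Cl)(C1C=CC=C1)C1C=CC=C1 | starting material
7 | chlorido[(1E)-3-methylbuta-1,3-dien-1-yl]bis(cyclopentadienyl)zirconium | C=C(C)/C=C/[Zr](Cl)(C1C=CC=C1)C1C=CC=C1 | intermediate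
8 | tert-butyldiphenyl{[(2Z,6E,9E)-3,7,11-trimethyldodeca-2,6,9,11-tetraen-1-yl]oxy}silane | C=C(C)/C=C/C/C(C)=C/CC/C(C)=C\CO[Si](c1ccccc1)(c1ccccc1)C(C)(C)C | intermediate
9 | (2Z,6E,9E)-3,7,11-trimethyldodeca-2,6,9,11-tetraen-1-ol | C=C(C)/C=C/C/C(C)=C/CC/C(C)=C\CO | intermediate
10 | [(2R,3S)-3-[(3E,6E)-4,8-dimethylnona-3,6,8-trien-1-yl]-3-methyloxiran-2-yl]methanol | OC[C@H]1O[C@@]1(C)CC/C=C(\C)C/C=C/C(C)=C | intermediate
11 | (2S,3S)-3-[(3E,6E)-4,8-dimethylnona-3,6,8-trien-1-yl]-3-methyloxirane-2-carbaldehyde | O=C[C@H]1O[C@@]1(C)CC/C=C(\C)C/C=C/C(C)=C | intermediate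
12 | bis(pinacolato)diboron | CC1(C)OB(OC1(C)C)B1OC(C)(C)C(C)(C)O1 | starting material
13 | (2S,3S)-3-[(3E,6S,7Z)-4,8-dimethyl-6,9-bis(4,4,5,5-tetramethyl-1,3,2-dioxaborolan-2-yl)nona-3,7-dien-1-yl]-3-methyloxirane-2-carbaldehyde | O=C[C@H]1O[C@@]1(C)CC/C=C(\C)C[C@H](B2OC(C)(C)C(C)(C)O2)/C=C(C)\CB2OC(C)(C)C(C)(C)O2 | intermediate
14 | (1(10)E,4S,5R,6R,7S,8S)-4,5-epoxy-8-(4,4,5,5-tetramethyl-1,3,2-dioxaborolan-2-yl)-6-[(4,4,5,5-tetramethyl-1,3,2-dioxaborolan-2-yl)oxy]germacra-1(10),11-diene | CC1(C)OB(O[C@@H]2[C@H](C(C)=C)[C@@H](B3OC(C)(C)C(C)(C)O3)C/C(C)=C/CC[C@]3(C)O[C@H]23)OC1(C)C | intermediate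
15 | (1(10)E,4S,5R,6R,7S,8S)-4,5-epoxy-8-(4,4,5,5-tetramethyl-1,3,2-dioxaborolan-2-yl)germacra-1(10),11-dien-6-ol | O[C@@H]1[C@H](C(C)=C)[C@@H](B2OC(C)(C)C(C)(C)O2)C/C(C)=C/CC[C@]2(C)O[C@H]12 | intermediate
16 | (1(10)E,4S,5R,6R,7S,8S)-4,5-epoxy-8-(4,4,5,5-tetramethyl-1,3,2-dioxaborolan-2-yl)germacra-1(10),11-dien-6-yl acetate | CC(=O)O[C@@H]1[C@H](C(C)=C)[C@@H](B2OC(C)(C)C(C)(C)O2)C/C(C)=C/CC[C@]2(C)O[C@H]12 | intermediate
17 | (1(10)E,4S,5R,6R,7R,8S)-6-acetoxy-4,5-epoxygermacra-1(10),11-dien-8-ol | CC(=O)O[C@@H]1[C@H](C(C)=C)[C@@H](O)C/C(C)=C/CC[C@]2(C)O[C@H]12 | intermediate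
18 | (1(10)E,4S,5R,6R,7R,8S)-6-acetoxy-4,5-epoxygermacra-1(10),11-dien-8-yl benzoate | CC(=O)O[C@@H]1[C@H](C(C)=C)[C@@H](OC(=O)c2ccccc2)C/C(C)=C/CC[C@]2(C)O[C@H]12 | intermediate
19 | (1(10)E,4S,5R,6R,7R,8S)-6-acetoxy-4,5-epoxygermacr-1(10)-en-8-yl benzoate | CC(=O)O[C@@H]1[C@H](C(C)C)[C@@H](OC(=O)c2ccccc2)C/C(C)=C/CC[C@]2(C)O[C@H]12 | target

**Step count and risks**

Total step count: 12. Longest linear sequence: 12 steps (nerol to 19).

Steps most likely to fail, riskiest first:

Step 8. The boryl–platinum species may consume the aldehyde, the diboration may stall at the dilution that ring closure needs, intermolecular allylboration may outrun ring closure, or facial control in the diboration may be incomplete. The fallback separates the two events and runs each in its established setting, setting out from 10. Diboration at ordinary concentration (Pt(dba)3, the same ligand, 12, THF, 60 °C), with no carbonyl group present, should give the bis(boronate) epoxy alcohol [(2R,3S)-3-[(3E,6S,7Z)-4,8-dimethyl-6,9-bis(4,4,5,5-tetramethyl-1,3,2-dioxaborolan-2-yl)nona-3,7-dien-1-yl]-3-methyloxiran-2-yl]methanol F1, which is isolated. Parikh–Doering oxidation (SO3·pyridine, DMSO, iPr2NEt, CH2Cl2, 0 °C, 0.003 M) then releases aldehyde 13, and warming to 40 °C should close the ring through 14; aqueous work-up gives 15, where the fallback rejoins the route. The ring closure itself is still an allylboration forming a ten-membered ring, so this fallback answers the one-flask incompatibility but not a failure of the macrocyclisation as such.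

Step 12. The ring alkene may be over-reduced, or the isopropenyl group, flanked by two acyloxy-bearing carbons, may fail to bind rhodium. The fallback reduces earlier and without a metal, setting out from 15. Diimide generated from 2-nitrobenzenesulfonyl hydrazide and Et3N (CH2Cl2, rt) should reduce the less hindered 1,1-disubstituted alkene to give the isopropyl hydroxy boronate (1(10)E,4S,5R,6R,7S,8S)-4,5-epoxy-8-(4,4,5,5-tetramethyl-1,3,2-dioxaborolan-2-yl)germacr-1(10)-en-6-ol F2. Acetylation as in step 9 gives the acetate (1(10)E,4S,5R,6R,7S,8S)-4,5-epoxy-8-(4,4,5,5-tetramethyl-1,3,2-dioxaborolan-2-yl)germacr-1(10)-en-6-yl acetate F3. Perborate oxidation as in step 10 gives the alcohol (1(10)E,4S,5R,6R,7R,8S)-6-acetoxy-4,5-epoxygermacr-1(10)-en-8-ol F4. Benzoylation as in step 11 then gives 19 directly, where the fallback ends.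

Step 10. Under the basic peroxide conditions the acetyl group may migrate from O6 to the newly freed O8 or be hydrolysed, which would scramble the two esters, and the hindered secondary boronate may oxidise slowly. The fallback uses a non-migrating group on O6, setting out from 15. Silylation (Et3SiOTf, 2,6-lutidine, CH2Cl2, −78 °C) gives the silyl ether (1(10)E,4S,5R,6R,7S,8S)-4,5-epoxy-8-(4,4,5,5-tetramethyl-1,3,2-dioxaborolan-2-yl)-6-(triethylsilyloxy)germacra-1(10),11-diene F5. Perborate oxidation gives the alcohol (1(10)E,4S,5R,6R,7R,8S)-4,5-epoxy-6-(triethylsilyloxy)germacra-1(10),11-dien-8-ol F6. Benzoylation gives the benzoate (1(10)E,4S,5R,6R,7R,8S)-4,5-epoxy-6-(triethylsilyloxy)germacra-1(10),11-dien-8-yl benzoate F7. Desilylation (HF·pyridine buffered with pyridine, THF, 0 °C) gives the alcohol (1(10)E,4S,5R,6R,7S,8S)-4,5-epoxy-6-hydroxygermacra-1(10),11-dien-8-yl benzoate F8. Acetylation as in step 9 then gives 18, where the fallback rejoins the route.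

Further compounds
F1 | step 8 | [(2R,3S)-3-[(3E,6S,7Z)-4,8-dimethyl-6,9-bis(4,4,5,5-tetramethyl-1,3,2-dioxaborolan-2-yl)nona-3,7-dien-1-yl]-3-methyloxiran-2-yl]methanol | OC[C@H]1O[C@@]1(C)CC/C=C(\C)C[C@H](B2OC(C)(C)C(C)(C)O2)/C=C(C)\CB2OC(C)(C)C(C)(C)O2
F2 | step 12 | (1(10)E,4S,5R,6R,7S,8S)-4,5-epoxy-8-(4,4,5,5-tetramethyl-1,3,2-dioxaborolan-2-yl)germacr-1(10)-en-6-ol | O[C@@H]1[C@H](C(C)C)[C@@H](B2OC(C)(C)C(C)(C)O2)C/C(C)=C/CC[C@]2(C)O[C@H]12
F3 | step 12 | (1(10)E,4S,5R,6R,7S,8S)-4,5-epoxy-8-(4,4,5,5-tetramethyl-1,3,2-dioxaborolan-2-yl)germacr-1(10)-en-6-yl acetate | CC(=O)O[C@@H]1[C@H](C(C)C)[C@@H](B2OC(C)(C)C(C)(C)O2)C/C(C)=C/CC[C@]2(C)O[C@H]12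
F4 | step 12 | (1(10)E,4S,5R,6R,7R,8S)-6-acetoxy-4,5-epoxygermacr-1(10)-en-8-ol | CC(=O)O[C@@H]1[C@H](C(C)C)[C@@H](O)C/C(C)=C/CC[C@]2(C)O[C@H]12
F5 | step 10 | (1(10)E,4S,5R,6R,7S,8S)-4,5-epoxy-8-(4,4,5,5-tetramethyl-1,3,2-dioxaborolan-2-yl)-6-(triethylsilyloxy)germacra-1(10),11-diene | CC[Si](CC)(CC)O[C@@H]1[C@H](C(C)=C)[C@@H](B2OC(C)(C)C(C)(C)O2)C/C(C)=C/CC[C@]2(C)O[C@H]12
F6 | step 10 | (1(10)E,4S,5R,6R,7R,8S)-4,5-epoxy-6-(triethylsilyloxy)germacra-1(10),11-dien-8-ol | CC[Si](CC)(CC)O[C@@H]1[C@H](C(C)=C)[C@@H](O)C/C(C)=C/CC[C@]2(C)O[C@H]12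
F7 | step 10 | (1(10)E,4S,5R,6R,7R,8S)-4,5-epoxy-6-(triethylsilyloxy)germacra-1(10),11-dien-8-yl benzoate | CC[Si](CC)(CC)O[C@@H]1[C@H](C(C)=C)[C@@H](OC(=O)c2ccccc2)C/C(C)=C/CC[C@]2(C)O[C@H]12
F8 | step 10 | (1(10)E,4S,5R,6R,7S,8S)-4,5-epoxy-6-hydroxygermacra-1(10),11-dien-8-yl benzoate | O[C@@H]1[C@H](C(C)=C)[C@@H](OC(=O)c2ccccc2)C/C(C)=C/CC[C@]2(C)O[C@H]12
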